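**Retrosynthetic overview**
1. C8–prenyl bond: made last by a Claisen–Cope shift of a 5-O-prenyl ether (8 → 11). The O-prenyl group first blocks the future 5-OH, then becomes the 8-prenyl group.
2. Ring C (O1–C2 and C3–O bonds, both stereocentres): one-flask catalytic asymmetric epoxidation and 6-endo phenol closure of the unprotected 2'-hydroxychalcone 6.
3. Chalcone 6: Claisen–Schmidt condensation of acetophenone 3 with isovanillin 4.
4. Acetophenone 3: mono-O-prenylation of the symmetric 2',6'-dihydroxy-4'-methoxyacetophenone 1.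
5. Ring order: rings A and B are bought (1 and 4); ring C is the only ring formed (step 3).

**Assumptions:** The target is the (2R,3R)-trans flavanonol encoded by the SMILES. Catalysts and simple reagents are not numbered. Cat-A is the N-[3,5-bis(trifluoromethyl)benzyl]quinuclidinium bromide of 1-[4-(trifluoromethyl)phenyl]-3-(9-deoxy-epi-quinidin-9-yl)urea, a bifunctional urea–quaternary ammonium phase-transfer catalyst. Its sense of induction on this substrate is assigned by analogy and is not established.

**Step 1**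
Reactants: 1 2',6'-dihydroxy-4'-methoxyacetophenone; 2 prenyl bromide (1-bromo-3-methylbut-2-ene)
Product: 3 2'-hydroxy-4'-methoxy-6'-(prenyloxy)acetophenone
Conditions: 2 (1.05 equiv), K2CO3 (1.2 equiv), acetone, 56 °C, 6 h
Reagents that add atoms: none
Why: Williamson ether synthesis; 1 is symmetric, and after the first O-alkylation the remaining OH is chelated to the C=O and far less nucleophilic, so mono-O-prenylation is selective (carbonate in acetone favours O- over C-alkylation).

**Step 2**
Reactants: 3 2'-hydroxy-4'-methoxy-6'-(prenyloxy)acetophenone; 4 isovanillin (3-hydroxy-4-methoxybenzaldehyde)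
Product: 6 (E)-3-(3-hydroxy-4-methoxyphenyl)-1-[2-hydroxy-4-methoxy-6-(prenyloxy)phenyl]prop-2-en-1-one (chalcone), via aldol adduct 5 (not isolated)
Conditions: KOH (6 equiv, 50% aq.), EtOH, 0 → 25 °C, 36 h; then 1 M HCl to pH 4, 0 °C
Reagents that add atoms: none
Why: Claisen–Schmidt condensation; the ketone enolate adds to the non-enolisable aldehyde and E1cB dehydration gives the E-enone. The aldehyde's phenoxide is meta to CHO and so does not deactivate it by conjugation, and the aryl prenyl ether is stable to base.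

**Step 3**
Reactants: 6 (E)-3-(3-hydroxy-4-methoxyphenyl)-1-[2-hydroxy-4-methoxy-6-(prenyloxy)phenyl]prop-2-en-1-one
Product: 8 (2R,3R)-3-hydroxy-2-(3-hydroxy-4-methoxyphenyl)-7-methoxy-5-(prenyloxy)chroman-4-one, via epoxy ketone 7 (not isolated)
Conditions: Cat-A (10 mol%), 30% aq. H2O2 (1.5 equiv), KOH (2.2 equiv, 1 M aq.), toluene–MTBE, −20 °C; then AcOH (5 equiv), 0 → 25 °C
Reagents that add atoms: hydrogen peroxide, OO
Why: Proposed new method: enantioselective Weitz–Scheffer epoxidation of a chalcone with free 2'- and 3-OH groups under bifunctional ion-pair catalysis, followed in the same flask by acid-triggered 6-endo closure. The urea N–H pair of Cat-A (less acidic than either phenol, so it stays neutral) is meant to chelate the 2'-oxido-aryl-ketone O,O unit, which reduces phenoxide donation into the enone and holds the phenoxide away from Cα (the 5-exo aurone pathway that 6'-alkoxy substrates follow under Algar–Flynn–Oyamada conditions). The neighbouring ammonium delivers HOO− to one face of Cβ and the peroxy-enolate closes to the trans-(2R,3S)-epoxide 7, which fixes C3 (R, retained). On acidification the re-protonated 2'-OH opens the p-anisyl-type benzylic C–O bond at Cβ with inversion, giving C2 (R) and the 2,3-trans ring; if partial ionisation occurs, C3 is untouched and trans is also the thermodynamic isomer. Closest known reactions: cinchona-ammonium phase-transfer epoxidation of phenol-protected chalcones with H2O2, and acid cyclisation of 2'-O-protected chalcone epoxides to dihydroflavonols. The quinidine series is chosen because cinchonine/quinidine-type ammonium salts give the (αR,βS) epoxide with simple chalcones; the quinine-derived pseudoenantiomer is the switch if the sense is reversed.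

**Step 4**
Reactants: 8 (2R,3R)-3-hydroxy-2-(3-hydroxy-4-methoxyphenyl)-7-methoxy-5-(prenyloxy)chroman-4-one
Product: 11 (2R,3R)-3,5-dihydroxy-2-(3-hydroxy-4-methoxyphenyl)-7-methoxy-8-prenylchroman-4-one (target CNP0302743.1), via ortho-Claisen dienone 9 (not isolated), via para-dienone 10 (not isolated)
Conditions: Eu(fod)3 (10 mol%), dry CHCl3 (amylene-stabilised), 60 °C, Ar, 16 h
Reagents that add atoms: none
Why: Eu(III)-catalysed aromatic Claisen–Cope (para-Claisen) rearrangement; Eu chelates C4=O and the 5-O-prenyl oxygen and the [3,3] shift gives the crowded C6 dienone 9. A second [3,3] (Cope) shift moves the allyl unit to C8 with the normal prenyl orientation (10), and tautomerisation gives the chelated 5-OH; C2 and C3 are not involved under these neutral conditions.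

**Compound list**
1 | 2',6'-dihydroxy-4'-methoxyacetophenone | CC(=O)c1c(O)cc(OC)cc1O | starting material
2 | prenyl bromide (1-bromo-3-methylbut-2-ene) | CC(C)=CCBr | starting material
3 | 2'-hydroxy-4'-methoxy-6'-(prenyloxy)acetophenone | CC(=O)c1c(O)cc(OC)cc1OCC=C(C)C | intermediate
4 | isovanillin (3-hydroxy-4-methoxybenzaldehyde) | COc1ccc(C=O)cc1O | starting material
5 | aldol adduct, 3-hydroxy-3-(3-hydroxy-4-methoxyphenyl)-1-[2-hydroxy-4-methoxy-6-(prenyloxy)phenyl]propan-1-one (racemic) | COc1ccc(C(O)CC(=O)c2c(O)cc(OC)cc2OCC=C(C)C)cc1O | intermediate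
6 | (E)-3-(3-hydroxy-4-methoxyphenyl)-1-[2-hydroxy-4-methoxy-6-(prenyloxy)phenyl]prop-2-en-1-one | COc1ccc(/C=C/C(=O)c2c(O)cc(OC)cc2OCC=C(C)C)cc1O | intermediate
7 | [(2R,3S)-3-(3-hydroxy-4-methoxyphenyl)oxiran-2-yl][2-hydroxy-4-methoxy-6-(prenyloxy)phenyl]methanone | O=C(c1c(O)cc(OC)cc1OCC=C(C)C)[C@@H]1O[C@H]1c1ccc(OC)c(O)c1 | intermediate
8 | (2R,3R)-3-hydroxy-2-(3-hydroxy-4-methoxyphenyl)-7-methoxy-5-(prenyloxy)chroman-4-one | COc1ccc([C@H]2Oc3cc(OC)cc(OCC=C(C)C)c3C(=O)[C@@H]2O)cc1O | intermediate
9 | ortho-Claisen dienone, (2R,3R)-3-hydroxy-2-(3-hydroxy-4-methoxyphenyl)-7-methoxy-6-(2-methylbut-3-en-2-yl)-2,3-dihydro-6H-chromene-4,5-dione (C6 epimers) | COc1ccc([C@H]2OC3=C(C(=O)C(C(C)(C)C=C)C(OC)=C3)C(=O)[C@@H]2O)cc1O | intermediate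
10 | para-dienone, (2R,3R)-3-hydroxy-2-(3-hydroxy-4-methoxyphenyl)-7-methoxy-8-(3-methylbut-2-enyl)-2,3-dihydro-8H-chromene-4,5-dione (C8 epimers) | COc1ccc([C@H]2OC3=C(C(=O)C=C(OC)C3CC=C(C)C)C(=O)[C@@H]2O)cc1O | intermediate
11 | (2R,3R)-3,5-dihydroxy-2-(3-hydroxy-4-methoxyphenyl)-7-methoxy-8-(3-methylbut-2-enyl)chroman-4-one | COc1ccc([C@H]2Oc3c(CC=C(C)C)c(OC)cc(O)c3C(=O)[C@@H]2O)cc1O | target

**Total step count:** 4. **Longest linear sequence:** 4 (1 → 3 → 6 → 8 → 11).

**Three steps most likely to fail**

Step 3 (the proposed new step). The phenoxide may slow the epoxidation, attack Cα to give an aurone, or the ee or its sense may be poor. The fallback uses known chemistry, sets out from 6 and comes back at 8. Both phenols of 6 are capped with MOMCl/NaH in DMF to give the bis(methoxymethyl) ether of the chalcone F1. A Juliá–Colonna epoxidation (poly-L-leucine, urea·H2O2, DBU, THF, 25 °C) then gives the (2R,3S)-epoxy ketone bis-MOM ether F2, in the sense established for poly-L-amino acids on chalcones. Dilute HCl in MeOH–THF at no more than 40 °C (to spare the prenyl ether) removes both MOM groups, and the freed 2'-OH closes 6-endo at the benzylic carbon to give 8.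

Step 4. The free 3-OH and 3'-OH may tie up Eu(III), or the reaction may stop at the ortho (reverse-prenyl) product. The fallback sets out from 8 and comes back at 11. The two hydroxyls are masked with TESCl/imidazole in DMF to give the 3,3'-bis(triethylsilyl) ether of 8 F3, the protected substrate class on which this rearrangement is established. Eu(fod)3 in CHCl3 at 60 °C (or PhCl at 85 °C) then gives the 8-prenyl-5-hydroxy bis(triethylsilyl) ether F4. HF·pyridine in THF at 0 °C removes the silyl groups to give 11.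

Step 2. The phenoxide of isovanillin may make the condensation slow and low-yielding. The fallback sets out from 4 and comes back at 6. Isovanillin is converted with dihydropyran/PPTS in CH2Cl2 into 4-methoxy-3-(tetrahydropyran-2-yloxy)benzaldehyde F5. This is condensed with 3 (KOH, EtOH, 25 °C) to give the 3-O-THP chalcone F6. PPTS in EtOH at 50 °C unmasks the phenol to give 6 without touching the prenyl ether.

**Further compounds**
F1 | step 3 | (E)-3-[4-methoxy-3-(methoxymethoxy)phenyl]-1-[4-methoxy-2-(methoxymethoxy)-6-(prenyloxy)phenyl]prop-2-en-1-one | COc1ccc(/C=C/C(=O)c2c(OCOC)cc(OC)cc2OCC=C(C)C)cc1OCOC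
F2 | step 3 | [(2R,3S)-3-[4-methoxy-3-(methoxymethoxy)phenyl]oxiran-2-yl][4-methoxy-2-(methoxymethoxy)-6-(prenyloxy)phenyl]methanone | O=C(c1c(OCOC)cc(OC)cc1OCC=C(C)C)[C@@H]1O[C@H]1c1ccc(OC)c(OCOC)c1
F3 | step 4 | (2R,3R)-2-[4-methoxy-3-(triethylsilyloxy)phenyl]-7-methoxy-5-(prenyloxy)-3-(triethylsilyloxy)chroman-4-one | COc1ccc([C@H]2Oc3cc(OC)cc(OCC=C(C)C)c3C(=O)[C@@H]2O[Si](CC)(CC)CC)cc1O[Si](CC)(CC)CC
F4 | step 4 | (2R,3R)-5-hydroxy-2-[4-methoxy-3-(triethylsilyloxy)phenyl]-7-methoxy-8-(3-methylbut-2-enyl)-3-(triethylsilyloxy)chroman-4-one | COc1ccc([C@H]2Oc3c(CC=C(C)C)c(OC)cc(O)c3C(=O)[C@@H]2O[Si](CC)(CC)CC)cc1O[Si](CC)(CC)CC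
F5 | step 2 | 4-methoxy-3-(tetrahydropyran-2-yloxy)benzaldehyde (racemic) | COc1ccc(C=O)cc1OC1CCCCO1
F6 | step 2 | (E)-1-[2-hydroxy-4-methoxy-6-(prenyloxy)phenyl]-3-[4-methoxy-3-(tetrahydropyran-2-yloxy)phenyl]prop-2-en-1-one | COc1ccc(/C=C/C(=O)c2c(O)cc(OC)cc2OCC=C(C)C)cc1OC1CCCCO1
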